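**Retrosynthetic overview**

1. Target 23 ⇐ acetonide and PMB removal ⇐ E1cB dehydration across C3–C4 of a 4-hydroxy lactone ⇐ syn reduction ⇐ 1,5-anti boron aldol (bond C2′–C3′) between lactone aldehyde 9 (C2–C6, C1′, C2′) and methyl ketone 13 (C3′–C15′; from decanal by Brown allylation, PMB ether, Wacker oxidation).
2. 9 ⇐ ozonolysis and lactol oxidation of cycloheptenol 7 ⇐ enantioselective nickel-catalysed reductive opening of the meso oxabicycle 6 ⇐ [4+3] cycloaddition of furan with an oxyallyl cation, which makes C2–C3 and C5–C6 in one operation.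
3. Feature used: ring oxygen O1 lies between two oxidised carbons (C2, C6) and C3=C4 is a dehydrated C4 carbinol, so C2–C3–C4–C5–C6–C1′–C2′ is a masked 3,5-dioxygenated heptane-1,7-dial with a hidden mirror plane through C4. O1, C2 and C6 map onto the oxygen and α-carbons of furan, C1′ and C2′ onto its β-carbons, and C3–C4–C5 onto the oxyallyl unit.
4. Ring order: the seven-membered carbocycle and the oxygen-bridged pyran ring form together (step 1); the bridge is opened (step 4), the carbocycle is cleaved and the pyran ring closes again as lactol, then lactone (steps 5 and 6); a temporary 1,3-dioxane (step 12) guards the syn-diol during the dehydration.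

Key step: step 1

Assumption: the sense of induction in step 4 is taken as (S)-BINAP giving (1R,6R)-7; should it be the reverse, (R)-BINAP is used and nothing else changes.

**Route**

Step 1
Reactants: 1 furan; 2 1,1,3,3-tetrabromoacetone
Product: 4 meso-8-oxabicyclo[3.2.1]oct-6-en-3-one, via 2,4-dibromo-8-oxabicyclo[3.2.1]oct-6-en-3-one 3 (not isolated)
Conditions: Zn–Ag couple, furan (excess), THF, −10 °C to rt; then Zn–Cu couple, NH4Cl, MeOH, −78 °C to rt
Reagents that add atoms: none
Why: Zinc reduces the tetrabromide to a zinc 1,3-dibromo-2-oxyallyl cation, a two-π-electron three-carbon electrophile, which adds across the 2,5-positions of furan in a [4+3] cycloaddition (concerted, or stepwise through a furan-stabilised oxocarbenium ion that collapses at once), and zinc then removes both C–Br bonds through the zinc enolates. The closest known reaction type is the oxyallyl cation–furan [4+3] cycloaddition, the standard entry to 8-oxabicyclo[3.2.1]oct-6-en-3-ones. Two rings close together: the seven-membered carbocycle by (4+3) cycloaddition and, through the same two C–C bonds across the furan oxygen, the six-membered oxygen ring that is the future lactone ring O1–C2–C3–C4–C5–C6. The two new stereocentres are the bridgeheads (future C2 and C6); suprafacial addition to furan forces them cis, so 4 is meso, and the bromine-bearing centres are erased by the reduction. The selectivity needed is cycloaddition over Friedel–Crafts-type substitution of furan and over self-condensation of the oxyallyl species; the two bromine substituents stabilise the cation, furan is used in excess, and both partners are symmetric, so no regiochemistry arises.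

Step 2
Reactants: 4 meso-8-oxabicyclo[3.2.1]oct-6-en-3-one
Product: 5 endo-8-oxabicyclo[3.2.1]oct-6-en-3-ol (meso; hydroxyl axial, on the face of the C6=C7 bridge)
Conditions: LiBH(s-Bu)3, THF, −78 °C; then NaOH, H2O2, 0 °C
Reagents that add atoms: none
Why: Sterically controlled ketone reduction, in which the bulky borohydride attacks the open equatorial face of the chair pyranone and should give the axial (endo) alcohol as one diastereomer; the centre is destroyed later and only serves to keep the material uniform.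

Step 3
Reactants: 5 endo-8-oxabicyclo[3.2.1]oct-6-en-3-ol
Product: 6 endo-3-[(tert-butyldimethylsilyl)oxy]-8-oxabicyclo[3.2.1]oct-6-ene (meso)
Conditions: TBSCl, imidazole, DMF, rt
Reagents that add atoms: tert-butyldimethylsilyl chloride, CC(C)(C)[Si](C)(C)Cl
Why: Standard silylation of a secondary alcohol, giving an ether that withstands the aluminium hydride, ozone and boron reagents that follow.

Step 4
Reactants: 6 endo-3-[(tert-butyldimethylsilyl)oxy]-8-oxabicyclo[3.2.1]oct-6-ene
Product: 7 (1R,6R)-6-[(tert-butyldimethylsilyl)oxy]cyclohept-3-en-1-ol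
Conditions: Ni(cod)2 (cat.), (S)-BINAP (cat.), i-Bu2AlH (slow addition), toluene, 60 °C; aq. potassium sodium tartrate
Reagents that add atoms: none
Why: Enantioselective reductive ring opening of an oxabicyclic alkene, in which zerovalent nickel–BINAP catalysed hydroalumination of the strained alkene is followed by β-oxygen elimination; the ligand chooses between the two enantiotopic alkene carbons, which fixes the bridgehead that keeps its oxygen and so sets the future C6 centre, while slow hydride addition keeps the uncatalysed background low.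

Step 5
Reactants: 7 (1R,6R)-6-[(tert-butyldimethylsilyl)oxy]cyclohept-3-en-1-ol
Product: 8 2-[(2S,4S)-4-[(tert-butyldimethylsilyl)oxy]-6-hydroxyoxan-2-yl]acetaldehyde (lactol, mixture of anomers)
Conditions: O3, CH2Cl2, −78 °C; then PPh3, −78 °C to rt
Reagents that add atoms: ozone, [O-][O+]=O
Why: Ozonolysis cleaves the only alkene to a 3-hydroxy-5-silyloxy heptanedial whose free hydroxyl closes onto the δ-aldehyde as a six-membered lactol, which tells the two chain ends apart without touching a stereocentre.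

Step 6
Reactants: 8 2-[(2S,4S)-4-[(tert-butyldimethylsilyl)oxy]-6-hydroxyoxan-2-yl]acetaldehyde
Product: 9 2-[(2S,4S)-4-[(tert-butyldimethylsilyl)oxy]-6-oxooxan-2-yl]acetaldehyde
Conditions: TEMPO (cat.), PhI(OAc)2, CH2Cl2 (anhydrous), rt; used without storage
Reagents that add atoms: none
Why: Oxoammonium oxidation (TEMPO/PhI(OAc)2) converts lactols to lactones quickly, whereas a non-hydrated aldehyde is inert in dry CH2Cl2, so only C2 should be raised to the acid level.

Step 7
Reactants: 10 decanal
Product: 11 (R)-tridec-1-en-4-ol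
Conditions: (−)-Ipc2BOMe, allylMgBr, Et2O, −78 °C to rt; then 10, −78 °C; NaOH, H2O2
Reagents that add atoms: allylmagnesium bromide, C=CC[Mg]Br
Why: Brown allylation, in which the allylborane of the (+)-α-pinene series delivers allyl through a chair six-membered transition state to the Si face of the unbranched aldehyde and sets the (R)-carbinol (future C6′) under reagent control.

Step 8
Reactants: 11 (R)-tridec-1-en-4-ol
Product: 12 1-methoxy-4-({[(4R)-tridec-1-en-4-yl]oxy}methyl)benzene
Conditions: NaH, 4-methoxybenzyl chloride, Bu4NI (cat.), DMF, 0 °C to rt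
Reagents that add atoms: 4-methoxybenzyl chloride, COc1ccc(CCl)cc1
Why: Williamson etherification, which installs the alkyl ether that the 1,5-anti aldol needs as its directing group and does not touch the stereocentre.

Step 9
Reactants: 12 1-methoxy-4-({[(4R)-tridec-1-en-4-yl]oxy}methyl)benzene
Product: 13 (4R)-4-[(4-methoxybenzyl)oxy]tridecan-2-one
Conditions: PdCl2 (cat.), CuCl, O2 (1 atm), DMF/H2O, rt
Reagents that add atoms: water, O
Why: Tsuji–Wacker oxidation, in which Markovnikov hydroxypalladation of the terminal alkene by divalent palladium gives the methyl ketone, with O2/CuCl as the terminal oxidant.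

Step 10
Reactants: 13 (4R)-4-[(4-methoxybenzyl)oxy]tridecan-2-one; 9 2-[(2S,4S)-4-[(tert-butyldimethylsilyl)oxy]-6-oxooxan-2-yl]acetaldehyde
Product: 15 (4S,6R)-4-[(tert-butyldimethylsilyl)oxy]-6-[(2R,6R)-2-hydroxy-6-[(4-methoxybenzyl)oxy]-4-oxopentadecyl]oxan-2-one, via dibutylboron enolate 14 (not isolated)
Conditions: Bu2BOTf, i-Pr2NEt, Et2O, −78 °C; then 9, −78 °C; MeOH, pH 7 buffer, H2O2, 0 °C
Reagents that add atoms: none
Why: Boron-mediated aldol of the kinetic methyl-side enolate, in which the β-(4-methoxybenzyl)oxy group directs 1,5-anti addition (the known 1,5-anti induction of β-alkoxy methyl ketone boron enolates) and so sets C2′ anti to C6′, with the 1,3-anti preference of the β-acyloxy aldehyde acting in the same sense.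

Step 11
Reactants: 15 (4S,6R)-4-[(tert-butyldimethylsilyl)oxy]-6-[(2R,6R)-2-hydroxy-6-[(4-methoxybenzyl)oxy]-4-oxopentadecyl]oxan-2-one
Product: 17 (4S,6R)-4-[(tert-butyldimethylsilyl)oxy]-6-[(2S,4R,6R)-2,4-dihydroxy-6-[(4-methoxybenzyl)oxy]pentadecyl]oxan-2-one, via diethylboron chelate 16 (not isolated)
Conditions: Et2BOMe, THF/MeOH, −78 °C; NaBH4, −78 °C; AcOH, then evaporation from MeOH
Reagents that add atoms: none
Why: Narasaka–Prasad reduction, in which the six-membered boron chelate of the β-hydroxy ketone takes axial external hydride and gives the syn-1,3-diol (C4′ syn to C2′), while the lactone is inert to NaBH4 at −78 °C.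

Step 12
Reactants: 17 (4S,6R)-4-[(tert-butyldimethylsilyl)oxy]-6-[(2S,4R,6R)-2,4-dihydroxy-6-[(4-methoxybenzyl)oxy]pentadecyl]oxan-2-one
Product: 18 (4S,6R)-4-[(tert-butyldimethylsilyl)oxy]-6-{[(4S,6S)-6-[(2R)-2-[(4-methoxybenzyl)oxy]undecyl]-2,2-dimethyl-1,3-dioxan-4-yl]methyl}oxan-2-one
Conditions: 2,2-dimethoxypropane, PPTS (cat.), CH2Cl2, rt
Reagents that add atoms: 2,2-dimethoxypropane, COC(C)(C)OC
Why: Acid-catalysed transacetalisation, which closes a chair 1,3-dioxane with both substituents equatorial on the syn-diol and removes the C2′ hydroxyl as an oxa-Michael donor before the enoate is made.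

Step 13
Reactants: 18 the acetonide of step 12
Product: 19 (4S,6S)-4-hydroxy-6-{[(4S,6S)-6-[(2R)-2-[(4-methoxybenzyl)oxy]undecyl]-2,2-dimethyl-1,3-dioxan-4-yl]methyl}oxan-2-one
Conditions: HF·pyridine, pyridine/THF, 0 °C to rt
Reagents that add atoms: none
Why: Fluoride desilylation under buffered conditions, which frees only the C4 hydroxyl and leaves the acetonide, PMB ether and lactone intact.

Step 14
Reactants: 19 the 4-hydroxy lactone of step 13
Product: 21 (6S)-6-{[(4S,6S)-6-[(2R)-2-[(4-methoxybenzyl)oxy]undecyl]-2,2-dimethyl-1,3-dioxan-4-yl]methyl}-5,6-dihydro-2H-pyran-2-one, via mesylate 20 (not isolated)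
Conditions: MsCl, Et3N (excess), CH2Cl2, 0 °C to rt
Reagents that add atoms: none
Why: Mesylation followed by E1cB elimination of the β-mesyloxy lactone, which should give the conjugated C3=C4 double bond and removes the auxiliary C4 centre.

Step 15
Reactants: 21 the unsaturated lactone of step 14
Product: 22 (6S)-6-{[(4S,6S)-6-[(2R)-2-hydroxyundecyl]-2,2-dimethyl-1,3-dioxan-4-yl]methyl}-5,6-dihydro-2H-pyran-2-one
Conditions: DDQ, CH2Cl2/pH 7 buffer, 0 °C to rt
Reagents that add atoms: none
Why: Oxidative cleavage of the PMB ether by hydride abstraction from the electron-rich benzylic position, to which the enoate and the acetonide are inert.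

Step 16
Reactants: 22 the acetonide alcohol of step 15
Product: 23 (6S)-6-[(2S,4S,6R)-2,4,6-trihydroxypentadecyl]-5,6-dihydro-2H-pyran-2-one (target)
Conditions: AcOH/H2O (4:1), rt
Reagents that add atoms: none
Why: Mild aqueous acid hydrolysis of the acetonide, chosen weak enough that the freed C2′ hydroxyl should not add to the enoate and the lactone should not open.

**Compound list**

1 | furan | c1ccoc1 | starting material
2 | 1,1,3,3-tetrabromoacetone | O=C(C(Br)Br)C(Br)Br | starting material
3 | 2,4-dibromo-8-oxabicyclo[3.2.1]oct-6-en-3-one (mixture of C–Br epimers, cis bridgeheads) | O=C1C(Br)[C@H]2C=C[C@@H](C1Br)O2 | intermediate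
4 | meso-8-oxabicyclo[3.2.1]oct-6-en-3-one | O=C1C[C@H]2C=C[C@@H](C1)O2 | intermediate
5 | endo-8-oxabicyclo[3.2.1]oct-6-en-3-ol (meso) | O[C@H]1C[C@H]2C=C[C@@H](C1)O2 | intermediate
6 | endo-3-[(tert-butyldimethylsilyl)oxy]-8-oxabicyclo[3.2.1]oct-6-ene (meso) | CC(C)(C)[Si](C)(C)O[C@H]1C[C@H]2C=C[C@@H](C1)O2 | intermediate
7 | (1R,6R)-6-[(tert-butyldimethylsilyl)oxy]cyclohept-3-en-1-ol | O[C@@H]1CC=CC[C@@H](O[Si](C)(C)C(C)(C)C)C1 | intermediate
8 | 2-[(2S,4S)-4-[(tert-butyldimethylsilyl)oxy]-6-hydroxyoxan-2-yl]acetaldehyde (anomers) | O=CC[C@@H]1C[C@H](O[Si](C)(C)C(C)(C)C)CC(O)O1 | intermediate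
9 | 2-[(2S,4S)-4-[(tert-butyldimethylsilyl)oxy]-6-oxooxan-2-yl]acetaldehyde | O=CC[C@@H]1C[C@H](O[Si](C)(C)C(C)(C)C)CC(=O)O1 | intermediate
10 | decanal | CCCCCCCCCC=O | starting material
11 | (R)-tridec-1-en-4-ol | CCCCCCCCC[C@@H](O)CC=C | intermediate
12 | 1-methoxy-4-({[(4R)-tridec-1-en-4-yl]oxy}methyl)benzene | CCCCCCCCC[C@@H](OCc1ccc(OC)cc1)CC=C | intermediate
13 | (4R)-4-[(4-methoxybenzyl)oxy]tridecan-2-one | CCCCCCCCC[C@@H](OCc1ccc(OC)cc1)CC(C)=O | intermediate
14 | dibutylboron enolate of 13 (methyl side) | CCCCCCCCC[C@@H](OCc1ccc(OC)cc1)CC(=C)OB(CCCC)CCCC | intermediate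
15 | (4S,6R)-4-[(tert-butyldimethylsilyl)oxy]-6-[(2R,6R)-2-hydroxy-6-[(4-methoxybenzyl)oxy]-4-oxopentadecyl]oxan-2-one | CCCCCCCCC[C@@H](OCc1ccc(OC)cc1)CC(=O)C[C@H](O)C[C@@H]1C[C@H](O[Si](C)(C)C(C)(C)C)CC(=O)O1 | intermediate
16 | C2′ O-diethylborinate of 15 (boron chelated by the C4′ ketone) | CCCCCCCCC[C@@H](OCc1ccc(OC)cc1)CC(=O)C[C@H](OB(CC)CC)C[C@@H]1C[C@H](O[Si](C)(C)C(C)(C)C)CC(=O)O1 | intermediate
17 | (4S,6R)-4-[(tert-butyldimethylsilyl)oxy]-6-[(2S,4R,6R)-2,4-dihydroxy-6-[(4-methoxybenzyl)oxy]pentadecyl]oxan-2-one | CCCCCCCCC[C@@H](OCc1ccc(OC)cc1)C[C@H](O)C[C@H](O)C[C@@H]1C[C@H](O[Si](C)(C)C(C)(C)C)CC(=O)O1 | intermediate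
18 | (4S,6R)-4-[(tert-butyldimethylsilyl)oxy]-6-{[(4S,6S)-6-[(2R)-2-[(4-methoxybenzyl)oxy]undecyl]-2,2-dimethyl-1,3-dioxan-4-yl]methyl}oxan-2-one | CCCCCCCCC[C@@H](OCc1ccc(OC)cc1)C[C@H]1C[C@@H](C[C@@H]2C[C@H](O[Si](C)(C)C(C)(C)C)CC(=O)O2)OC(C)(C)O1 | intermediate
19 | (4S,6S)-4-hydroxy-6-{[(4S,6S)-6-[(2R)-2-[(4-methoxybenzyl)oxy]undecyl]-2,2-dimethyl-1,3-dioxan-4-yl]methyl}oxan-2-one | CCCCCCCCC[C@@H](OCc1ccc(OC)cc1)C[C@H]1C[C@@H](C[C@@H]2C[C@H](O)CC(=O)O2)OC(C)(C)O1 | intermediate
20 | C4 methanesulfonate of 19 | CCCCCCCCC[C@@H](OCc1ccc(OC)cc1)C[C@H]1C[C@@H](C[C@@H]2C[C@H](OS(C)(=O)=O)CC(=O)O2)OC(C)(C)O1 | intermediate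
21 | (6S)-6-{[(4S,6S)-6-[(2R)-2-[(4-methoxybenzyl)oxy]undecyl]-2,2-dimethyl-1,3-dioxan-4-yl]methyl}-5,6-dihydro-2H-pyran-2-one | CCCCCCCCC[C@@H](OCc1ccc(OC)cc1)C[C@H]1C[C@@H](C[C@@H]2CC=CC(=O)O2)OC(C)(C)O1 | intermediate
22 | (6S)-6-{[(4S,6S)-6-[(2R)-2-hydroxyundecyl]-2,2-dimethyl-1,3-dioxan-4-yl]methyl}-5,6-dihydro-2H-pyran-2-one | CCCCCCCCC[C@@H](O)C[C@H]1C[C@@H](C[C@@H]2CC=CC(=O)O2)OC(C)(C)O1 | intermediate
23 | (6S)-6-[(2S,4S,6R)-2,4,6-trihydroxypentadecyl]-5,6-dihydro-2H-pyran-2-one | CCCCCCCCC[C@@H](O)C[C@H](O)C[C@H](O)C[C@@H]1CC=CC(=O)O1 | target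

**Step count and risks**

Total steps: 16. Longest linear sequence: 13 (steps 1–6 and 10–16); steps 7–9 are the side branch.

Step 4. What may go wrong: incomplete discrimination of the two enantiotopic alkene carbons because of a ligand-free or uncatalysed hydroalumination background, or plain reduction of the alkene without bridge opening. The fallback sets out from 6 and replaces catalytic ring opening by reagent-controlled hydroboration and a Baeyer–Villiger cleavage. Hydroboration with the appropriate antipode of Ipc2BH followed by NaOH/H2O2 should give 3-endo-[(tert-butyldimethylsilyl)oxy]-8-oxabicyclo[3.2.1]octan-6-exo-ol F1, with the hydroxyl on the carbon next to the bridgehead that is to become C2. Dess–Martin oxidation gives 3-endo-[(tert-butyldimethylsilyl)oxy]-8-oxabicyclo[3.2.1]octan-6-one F2. Baeyer–Villiger oxidation (mCPBA, NaHCO3), in which the oxygen-bearing bridgehead migrates with retention, gives 7-[(tert-butyldimethylsilyl)oxy]-2,9-dioxabicyclo[3.3.1]nonan-3-one F3. One equivalent of i-Bu2AlH at −78 °C reduces its lactone carbonyl; the resulting hemiacetal ester collapses to the side-chain aldehyde and the ring lactol, and the route is rejoined at 8.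

Step 6. What may go wrong: over-oxidation of the free aldehyde beside the lactol, or loss of the β-acyloxy aldehyde by E1cB opening of the lactone during oxidation and isolation. The fallback sets out from 8 and differentiates the chain ends by exhaustive oxidation followed by chemoselective reduction. NaClO2/NaH2PO4/2-methylbut-2-ene after the TEMPO/PhI(OAc)2 treatment (or TEMPO/PhI(OAc)2 in aqueous MeCN) should give 2-[(2S,4S)-4-[(tert-butyldimethylsilyl)oxy]-6-oxooxan-2-yl]acetic acid F4. BH3·SMe2 reduces the carboxylic acid in the presence of the lactone to (4S,6R)-4-[(tert-butyldimethylsilyl)oxy]-6-(2-hydroxyethyl)oxan-2-one F5. Dess–Martin oxidation buffered with NaHCO3 then gives 9, which is used at once, and the route is rejoined at 9.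

Step 10. What may go wrong: poor facial selectivity at C2′ if the enolate 1,5-induction and the aldehyde bias do not dominate cleanly, or amine-induced β-elimination in the aldehyde. The fallback sets out from 13 and moves stereocontrol from the enolate to the aldehyde under base-free Lewis acid conditions. Kinetic silylation (LiN(SiMe3)2, Me3SiCl, THF, −78 °C) should give (R)-trimethyl{[4-[(4-methoxybenzyl)oxy]tridec-1-en-2-yl]oxy}silane F6. A Mukaiyama aldol of F6 with 9 (BF3·OEt2, CH2Cl2, −78 °C) proceeds through an open transition state in which the β-acyloxy centre directs 1,3-anti addition, which is the same C2′ configuration, and the route is rejoined at 15.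

**Further compounds**

F1 | step 4 | 3-endo-[(tert-butyldimethylsilyl)oxy]-8-oxabicyclo[3.2.1]octan-6-exo-ol | CC(C)(C)[Si](C)(C)O[C@H]1C[C@H]2C[C@H](O)[C@@H](C1)O2
F2 | step 4 | 3-endo-[(tert-butyldimethylsilyl)oxy]-8-oxabicyclo[3.2.1]octan-6-one | CC(C)(C)[Si](C)(C)O[C@H]1C[C@H]2CC(=O)[C@@H](C1)O2
F3 | step 4 | 7-[(tert-butyldimethylsilyl)oxy]-2,9-dioxabicyclo[3.3.1]nonan-3-one | CC(C)(C)[Si](C)(C)O[C@H]1C[C@H]2CC(=O)O[C@@H](C1)O2
F4 | step 6 | 2-[(2S,4S)-4-[(tert-butyldimethylsilyl)oxy]-6-oxooxan-2-yl]acetic acid | OC(=O)C[C@@H]1C[C@H](O[Si](C)(C)C(C)(C)C)CC(=O)O1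
F5 | step 6 | (4S,6R)-4-[(tert-butyldimethylsilyl)oxy]-6-(2-hydroxyethyl)oxan-2-one | OCC[C@@H]1C[C@H](O[Si](C)(C)C(C)(C)C)CC(=O)O1
F6 | step 10 | (R)-trimethyl{[4-[(4-methoxybenzyl)oxy]tridec-1-en-2-yl]oxy}silane | CCCCCCCCC[C@@H](OCc1ccc(OC)cc1)CC(=C)O[Si](C)(C)C
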